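A percentage point of excess, right-handed substrate over left-handed substrate among what is left of the two, is the unit of this examination.

the same everywhere: left-handed substrate 0.39 M; right-handed substrate 0.39 M; partner 0.468 M; protic impurity 0.117 M; added ligand 11 mM

| flask | catalyst | remark | time |
|---|---|---|---|
| summer | 2.4 mM | run made earlier |  |
| noon | 4.8 mM | run made earlier |  |
| dawn | 8.1 mM | run made earlier |  |
| ash | 2.3 mM |  | 40 min |
| larch | 10 mM |  | 40 min |

- summer (time / min: right-handed substrate / %, left-handed substrate / %): 2.50: 49.2, 41.5; 8.00: 45.5, 37.0; 12.0: 43.0, 35.9; 20.0: 40.2, 36.1; 30.0: 38.0, 36.8
- noon (time / min: right-handed substrate / %, left-handed substrate / %): 6.00: 44.6, 31.7; 12.0: 40.0, 30.3; 15.0: 37.9, 30.6; 25.0: 34.3, 31.2; 30.0: 33.7, 31.1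
- dawn (time / min: right-handed substrate / %, left-handed substrate / %): 2.50: 47.6, 30.5; 4.00: 45.7, 27.3; 8.00: 40.9, 26.0; 15.0: 34.8, 26.0; 30.0: 30.1, 28.8

(scatter of a reading: 0.3 percentage points)

- catalyst is single-handed; left-handed substrate and right-handed substrate are mirror images of each other, charged as a racemate, each of them at the stated concentration
- the earlier runs were read with a standard deviation of 0.3 percentage points
- steps that have been proposed: catalyst + added ligand <-> idle complex; partner + protic impurity -> quenched reagent; partner + catalyst + right-handed substrate -> catalyst + right-handed product; left-handed substrate <-> right-handed substrate; partner + catalyst + left-handed substrate -> catalyst + left-handed product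
- an excess is the difference of the two amounts in percent of their sum
- an excess is below zero if the other one leads

* which of the two ends with the higher excess of right-handed substrate over left-handed substrate among what is left of the two ("neither" if they lie within 2 percentage points) (ash / larch / neither)
* excess of right-handed substrate over left-handed substrate among what is left of the two at the end, ash
* excess of right-handed substrate over left-handed substrate among what is left of the two at the end, larch

**Where in the readings does an excess decay?** Late in the dawn run, where the sum of the two substrates goes from 60.8% to 58.9% while right-handed substrate falls and left-handed substrate rises. The gap between them shrinks from 8.8 percentage points to 1.3 points in 15.0 min. Read as first-order decay, that makes 5.44 min the time in which the gap halves: the gap half-life, the relaxation half-life of the racemisation.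

**Does the catalyst enter it?** The summer run, with 2.4 mM of catalyst against 8.1 mM, gives 5.64 min over its last readings, about the same. So I carry one value.

**But reaction was still running in that window. Isn't the gap being fed?** Yes. Consuming left-handed substrate faster widens the gap, so decay by itself gives a low reckoning, not a bound.

**Then the low reckonings?** Ash lies nearest the summer run and larch nearest the dawn run. Their last readings give excesses of 1.60% and 2.21% at 30.0 min. My low reckonings at 40 min are then 0.448% for ash and 0.617% for larch, 0.17 points apart against a margin of 2 points.

The forecast, by its own judgement, says neither: ash 0.8% (0.3% to 1.4%) and larch 0.6% (0.2% to 1.2%). Its ash figure stands above my low reckoning, “leaving a small residual source in ash”.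

The flasks give neither: ash 1.04%, larch 1.43%, which is above the forecast's high end.

    catalyst + added ligand ⇌ idle complex (K = 4100 L mol⁻¹, k = 0.197 L mol⁻¹ s⁻¹)
    partner + protic impurity → quenched reagent (k = 0.171 L mol⁻¹ s⁻¹)
    partner + catalyst + right-handed substrate → catalyst + right-handed product (k = 0.0269 L² mol⁻² s⁻¹)
    left-handed substrate ⇌ right-handed substrate (k = 0.00117 s⁻¹)
    partner + catalyst + left-handed substrate → catalyst + left-handed product (k = 2.03 L² mol⁻² s⁻¹)

The gap half-life as read, with nothing feeding the gap, takes ash from 4.77% at 20.0 min to 0.373%. It takes larch, stopped in a neighbouring flask at 25 min with 5.48%, to 0.810%. Both flasks stand higher , and neither is at rest at 40 min. By 400 min, c(partner) in larch goes from 1.81% to 0% of its charge and the excess to 0%. In ash, c(partner) falls from 33.5% to 15.8% of its charge, left-handed product rises from 24.6% to 35.0%, and the excess stands at 0.200%.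

(The earlier runs and the new flask stem from a simulated flask on assumed constants; scatter was added.)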